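**Plan**
1. Retrosynthesis: the two CH2OH groups and the two phenols are traced back to N-acyl sultam carbonyls and aryl acetates (one hydride step); then the two ring C–C bonds of the oxolane, C2–C3 and C4–C5, are cut in one operation.
2. Enabling feature: the oxolane holds a bis-benzylic C2–O1–C5 ether unit flanked by the two guaiacyl rings, which is a diaryl carbonyl ylide in disguise, and a C3–C4 unit with two trans one-carbon branches, which is a fumaric acid derivative; a 1,3-dipolar cycloaddition joins them.
3. Forward: styrene self-metathesis gives the symmetrical stilbene and epoxidation the oxirane, whose own C–C bond is later cleaved by photoinduced electron transfer to unmask the ylide; the chiral dipolarophile comes in one step from fumaryl chloride; the oxolane, the only ring built, arises in the cycloaddition; LiAlH4 then reduces and deprotects.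
4. Stereochemistry: cis-2,5-diaryl from the W-shaped ylide and trans-3,4 from the E double bond (only one relative configuration is possible); absolute configuration from two (2R)-bornane-10,2-sultam auxiliaries, which expose one face of the C2-symmetric fumaroyl unit.

Key step: step 4

Assumption: the (2R)-sultam is taken to direct the uncatalysed dipolar addition to the Cα-re faces of the fumaroyl unit, as in the accepted model for thermal additions to N-enoyl bornane-10,2-sultams; this sense is derived from the model, not from a precedent with carbonyl ylides, and the mirror-image sultam would be used if it proved opposite.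

**Step 1**
Reactants: 1 4-acetoxy-3-methoxystyrene (two molecules)
Product: 2 (E)-1,2-bis(4-acetoxy-3-methoxyphenyl)ethene
Conditions: second-generation Grubbs catalyst RuCl2(=CHPh)(PCy3)(H2IMes) (cat.), CH2Cl2, 40 °C, argon sweep
Reagents that add atoms: none
Why: Olefin self-metathesis of a terminal styrene, driven by loss of ethene, should give the more stable E-stilbene through secondary metathesis, and aryl acetates are inert to the ruthenium carbene.

**Step 2**
Reactants: 2 (E)-1,2-bis(4-acetoxy-3-methoxyphenyl)ethene
Product: 3 rac-trans-2,3-bis(4-acetoxy-3-methoxyphenyl)oxirane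
Conditions: mCPBA, CH2Cl2 / aq. NaHCO3 (two-phase), 0 °C to rt
Reagents that add atoms: mCPBA, O=C(OO)c1cccc(Cl)c1
Why: Prilezhaev epoxidation transfers oxygen syn to the stilbene double bond to give the racemic trans-oxirane while the bicarbonate layer removes the acid that could open it; the two new stereocentres need no control because both are erased when the oxirane C–C bond is cleaved in step 4.

**Step 3**
Reactants: 4 (2R)-bornane-10,2-sultam (two equivalents); 5 fumaryl chloride
Product: 6 N,N'-fumaroylbis[(2R)-bornane-10,2-sultam]
Conditions: NaH, toluene, rt; then 5, rt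
Reagents that add atoms: none
Why: N-acylation of the sodium salt of the sultam by the bis(acid chloride) is the standard preparation of N-enoyl sultams (nucleophilic acyl substitution), forms no stereocentre and keeps the E geometry.

**Step 4**
Reactants: 3 rac-trans-2,3-bis(4-acetoxy-3-methoxyphenyl)oxirane (slight excess); 6 N,N'-fumaroylbis[(2R)-bornane-10,2-sultam]
Product: 9 N,N'-{[(2R,3S,4S,5S)-2,5-bis(4-acetoxy-3-methoxyphenyl)oxolane-3,4-diyl]dicarbonyl}bis[(2R)-bornane-10,2-sultam], via ring-opened oxirane radical cation 7 (not isolated), via W-shaped carbonyl ylide 8 (not isolated)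
Conditions: 9,10-dicyanoanthracene (cat.), biphenyl, MeCN/CH2Cl2, 405 nm LED, degassed (argon), 0 °C
Reagents that add atoms: none
Why: Excited 9,10-dicyanoanthracene, relayed by biphenyl, takes one electron from 3, the oxirane C–C bond of the radical cation breaks to give 7, and back electron transfer from the sensitiser radical anion gives carbonyl ylide 8, which settles in its exo,exo (W) form whichever epoxide isomer is used. Ylide 8, an electron-rich 4π dipole over C–O–C, adds across the electron-poor C=C of 6 in a concerted suprafacial 1,3-dipolar cycloaddition; the closest known reaction type is the trapping of photogenerated stilbene oxide ylides by fumarates and fumaronitrile, which is stereospecific in the dipolarophile. The oxolane ring is closed by this [3+2] cycloaddition itself, both C–C bonds forming in one transition state, so no separate ring-closure mode has to be obeyed. C2 and C5 become cis because both aryl groups sit on the outer positions of the W ylide, and C3 and C4 stay trans because the E geometry of the fumaroyl unit is retained; as the ylide has two mirror planes and 6 a twofold axis, regiochemistry and endo/exo orientation are degenerate and only one relative configuration can form. The one selectivity needed is therefore π-facial: each sultam, in the s-cis conformation with C=O anti to SO2, shields the Cα-si face with its pseudo-axial sulfonyl oxygen, the two auxiliaries act in concert, and addition to the re,re face sets C3 and C4 in the sense required (C2 and C5 follow from them). Any minor facial diastereomer should be separable at this stage by crystallisation or chromatography of 9.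

**Step 5**
Reactants: 9 N,N'-{[(2R,3S,4S,5S)-2,5-bis(4-acetoxy-3-methoxyphenyl)oxolane-3,4-diyl]dicarbonyl}bis[(2R)-bornane-10,2-sultam]
Product: 10 [(2R,3R,4R,5S)-2,5-bis(4-hydroxy-3-methoxyphenyl)oxolane-3,4-diyl]dimethanol
Conditions: LiAlH4 (excess), THF, 0 °C to rt; then H2O, aq. KNaC4H4O6 (potassium sodium tartrate) work-up
Reagents that add atoms: none
Why: Hydride reduction with LiAlH4 should convert both activated N-acyl sultams into primary alcohols with release of the intact auxiliary and cleave both aryl acetates in the same operation, while no stereocentre is touched because the α-carbons are not equilibrated and the benzylic ether carbons are inert to hydride.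

**Compound list**
1 | 4-acetoxy-3-methoxystyrene (4-ethenyl-2-methoxyphenyl acetate) | C=Cc1ccc(OC(C)=O)c(OC)c1 | starting material
2 | (E)-1,2-bis(4-acetoxy-3-methoxyphenyl)ethene | CC(=O)Oc1ccc(/C=C/c2ccc(OC(C)=O)c(OC)c2)cc1OC | intermediate
3 | rac-trans-2,3-bis(4-acetoxy-3-methoxyphenyl)oxirane (racemate; the (2S,3S) enantiomer is drawn) | CC(=O)Oc1ccc([C@@H]2O[C@H]2c2ccc(OC(C)=O)c(OC)c2)cc1OC | intermediate
4 | (2R)-bornane-10,2-sultam [(1S)-(−)-2,10-camphorsultam] | CC1(C)[C@@H]2CC[C@]13CS(=O)(=O)N[C@@H]3C2 | starting material
5 | fumaryl chloride | O=C(Cl)/C=C/C(=O)Cl | starting material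
6 | N,N'-fumaroylbis[(2R)-bornane-10,2-sultam] | O=C(/C=C/C(=O)N1[C@@H]2C[C@H]3CC[C@]2(CS1(=O)=O)C3(C)C)N1[C@@H]2C[C@H]3CC[C@]2(CS1(=O)=O)C3(C)C | intermediate
7 | ring-opened radical cation of 3 (ylide 8 less one electron) | CC(=O)Oc1ccc(/C=[O+]/[CH]c2ccc(OC(C)=O)c(OC)c2)cc1OC | intermediate (not isolated)
8 | W-shaped (exo,exo) bis(4-acetoxy-3-methoxyphenyl) carbonyl ylide | CC(=O)Oc1ccc(/C=[O+]/[CH-]c2ccc(OC(C)=O)c(OC)c2)cc1OC | intermediate (not isolated)
9 | N,N'-{[(2R,3S,4S,5S)-2,5-bis(4-acetoxy-3-methoxyphenyl)oxolane-3,4-diyl]dicarbonyl}bis[(2R)-bornane-10,2-sultam] (aryl groups cis, acyl groups trans) | COc1cc([C@H]2O[C@@H](c3ccc(OC(C)=O)c(OC)c3)[C@@H](C(=O)N3[C@@H]4C[C@H]5CC[C@]4(CS3(=O)=O)C5(C)C)[C@@H]2C(=O)N2[C@@H]3C[C@H]4CC[C@]3(CS2(=O)=O)C4(C)C)ccc1OC(C)=O | intermediate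
10 | [(2R,3R,4R,5S)-2,5-bis(4-hydroxy-3-methoxyphenyl)oxolane-3,4-diyl]dimethanol | COc1cc([C@H]2O[C@@H](c3ccc(O)c(OC)c3)[C@@H](CO)[C@@H]2CO)ccc1O | target

**Totals**
Total step count: 5. Longest linear sequence: 4 (steps 1, 2, 4, 5).

**Steps most likely to fail**

Step 4. The auxiliaries may discriminate the two faces of the fumaroyl unit poorly in an uncatalysed dipolar addition, and the short-lived ylide may reclose to epoxide faster than it is trapped by the bulky dipolarophile. The fallback gives up auxiliary control for resolution. It sets out from 3: the same sensitised irradiation with dimethyl fumarate in place of 6 should give the racemic diester rac-dimethyl (2R,3S,4S,5S)-2,5-bis(4-acetoxy-3-methoxyphenyl)oxolane-3,4-dicarboxylate F1 with the full relative configuration. LiAlH4 in THF should reduce both esters and cleave both acetates to the racemic tetraol F2. Preparative chromatography on a chiral stationary phase then separates the enantiomers, and the route is rejoined at 10.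

Step 2. The carboxylic acid by-product may open the benzylic epoxide or induce its hydride-shift rearrangement as it forms. The fallback replaces direct oxygen transfer by a halohydrin sequence. It sets out from 2: NBS in wet DMSO should add bromine and hydroxyl anti to give the bromohydrin rac-erythro-2-bromo-1,2-bis(4-acetoxy-3-methoxyphenyl)ethan-1-ol F3. Anhydrous K2CO3 in MeCN closes it by intramolecular displacement under non-acidic conditions, and the route is rejoined at 3. Any loss of anti selectivity is harmless, since both epoxide isomers give the same ylide.

Step 5. Reduction may stop at the hindered second acyl sultam, the basic hydride may epimerise an α-carbon before reduction, and the phenolic tetraol may be retained on the aluminium salts. The fallback separates cleavage from reduction. It sets out from 9: LiOH/H2O2 in THF/H2O at 0 °C should hydrolyse both acyl sultams and both acetates to the diacid (2R,3S,4S,5S)-2,5-bis(4-hydroxy-3-methoxyphenyl)oxolane-3,4-dicarboxylic acid F4, with recovery of the auxiliary. BH3·THF then reduces the two carboxylic acids chemoselectively, and the route is rejoined at 10.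

**Further compounds**
F1 | step 4 | rac-dimethyl (2R,3S,4S,5S)-2,5-bis(4-acetoxy-3-methoxyphenyl)oxolane-3,4-dicarboxylate (racemate; one enantiomer drawn) | COc1cc([C@H]2O[C@@H](c3ccc(OC(C)=O)c(OC)c3)[C@@H](C(=O)OC)[C@@H]2C(=O)OC)ccc1OC(C)=O
F2 | step 4 | racemate of 10 (10 together with its mirror image; the mirror image is drawn) | COc1cc([C@@H]2O[C@H](c3ccc(O)c(OC)c3)[C@H](CO)[C@H]2CO)ccc1O
F3 | step 2 | rac-erythro-2-bromo-1,2-bis(4-acetoxy-3-methoxyphenyl)ethan-1-ol (racemate; the (1S,2R) enantiomer is drawn) | CC(=O)Oc1ccc([C@H](O)[C@H](Br)c2ccc(OC(C)=O)c(OC)c2)cc1OC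
F4 | step 5 | (2R,3S,4S,5S)-2,5-bis(4-hydroxy-3-methoxyphenyl)oxolane-3,4-dicarboxylic acid | COc1cc([C@H]2O[C@@H](c3ccc(O)c(OC)c3)[C@@H](C(=O)O)[C@@H]2C(=O)O)ccc1O
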